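**Retrosynthetic overview**
- The acid comes from its methyl ester. The C11=C12 (E) alkene is made by Julia–Kocienski olefination, and C10 is set by Evans alkylation of an allylic bromide (C9–C10).
- The allylic bromide comes from an (E)-enal made by a crossed Mukaiyama aldol plus dehydration. This aldol joins the dioxane carbaldehyde to the butanal enol silane (C7–C8) and is the central fragment union.
- The 1,2-dioxane is closed by a 6-exo oxa-Michael addition of a tertiary hydroperoxide onto an enoate (O2–C3, sets C3). The hydroperoxide comes from inversive perhydrolysis of a 2,2-disubstituted epoxide (C6).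
- The epoxide comes from Sharpless epoxidation, methyl cuprate opening and epoxide re-closure. C4 is set by conjugate addition–elimination of an Evans butanoyl imide onto a 2-(bromomethyl)acrylate (C4–C5).
- Ring order: the 1,2-dioxane is the only ring of the target and is formed once (step 12), before the side chain is grown.

Assumption: the target is taken as the (3S,4R,6S)-dioxane with a (1E,4R,5E)-2,4-diethylocta-1,5-dienyl chain, as read from the SMILES. Anhydrous ethereal H2O2 is prepared in the usual way from 30% H2O2. This is a proposed route and has not been run; the stereochemical outcomes are reasoned from models and analogy.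

**Step 1**
Reactants: 1 (4S)-4-benzyl-1,3-oxazolidin-2-one; 2 butanoyl chloride
Product: 3 (4S)-4-benzyl-3-butanoyl-1,3-oxazolidin-2-one
Conditions: n-BuLi, THF, −78 °C; then 2, −78 → 0 °C
Reagents that add atoms: none
Why: N-acylation of the lithiated oxazolidinone (Evans auxiliary attachment) is routine and leaves the auxiliary stereocentre untouched.

**Step 2**
Reactants: 3 (4S)-4-benzyl-3-butanoyl-1,3-oxazolidin-2-one; 4 tert-butyl 2-(bromomethyl)prop-2-enoate
Product: 5 tert-butyl (4R)-4-{[(4S)-4-benzyl-2-oxo-1,3-oxazolidin-3-yl]carbonyl}-2-methylidenehexanoate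
Conditions: NaN(SiMe3)2, THF, −78 °C; then 4, −78 → −40 °C
Reagents that add atoms: none
Why: Evans asymmetric alkylation in which the chelated Z-sodium enolate adds in conjugate (Michael) fashion to the acrylate and expels bromide (SN2′ addition–elimination) on the face opposite the benzyl group, setting C4 as R.

**Step 3**
Reactants: 5 tert-butyl (4R)-4-{[(4S)-4-benzyl-2-oxo-1,3-oxazolidin-3-yl]carbonyl}-2-methylidenehexanoate
Product: 6 tert-butyl (4R)-4-(hydroxymethyl)-2-methylidenehexanoate
Conditions: LiBH4, MeOH (1 equiv), Et2O, 0 °C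
Reagents that add atoms: none
Why: Reductive cleavage of the N-acyl oxazolidinone by borohydride is much faster than reduction of the hindered tert-butyl ester, so only the exocyclic imide carbonyl is reduced and the auxiliary is recovered.

**Step 4**
Reactants: 6 tert-butyl (4R)-4-(hydroxymethyl)-2-methylidenehexanoate
Product: 7 tert-butyl (4R)-4-formyl-2-methylidenehexanoate
Conditions: Dess–Martin periodinane, NaHCO3, CH2Cl2, 0 °C → rt; used crude
Reagents that add atoms: none
Why: Buffered Dess–Martin oxidation gives the α-branched aldehyde without epimerisation of C4.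

**Step 5**
Reactants: 7 tert-butyl (4R)-4-formyl-2-methylidenehexanoate
Product: 8 tert-butyl (4R)-4-ethyl-2-methylidenehex-5-enoate
Conditions: Ph3PCH3Br, KN(SiMe3)2, THF, −78 → 0 °C (1.05 equiv ylide)
Reagents that add atoms: methyltriphenylphosphonium bromide, C[P+](c1ccccc1)(c1ccccc1)c1ccccc1.[Br-]
Why: Wittig methylenation of the aldehyde is fast at −78 °C, so the hindered 2-alkylacrylate is spared and C4 is not epimerised; the vinyl group masks C3 for later.

**Step 6**
Reactants: 8 tert-butyl (4R)-4-ethyl-2-methylidenehex-5-enoate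
Product: 9 (4R)-4-ethyl-2-methylidenehex-5-en-1-ol
Conditions: i-Bu2AlH (2.5 equiv), CH2Cl2, −78 → 0 °C; KNaC4H4O6 (aq) work-up
Reagents that add atoms: none
Why: 1,2-reduction of the unsaturated ester by i-Bu2AlH gives the 2-substituted allylic alcohol and does not touch the isolated vinyl group.

**Step 7**
Reactants: 9 (4R)-4-ethyl-2-methylidenehex-5-en-1-ol
Product: 10 {(2R)-2-[(2R)-2-ethylbut-3-en-1-yl]oxiran-2-yl}methanol
Conditions: Ti(OiPr)4 (10 mol%), D-(−)-diisopropyl tartrate (12 mol%), t-BuOOH (anhydrous, isooctane), 4 Å MS, CH2Cl2, −20 °C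
Reagents that add atoms: tert-butyl hydroperoxide, CC(C)(C)OO
Why: Sharpless asymmetric epoxidation under reagent control (D-tartrate gives the R epoxy alcohol, by analogy with L-tartrate giving (S)-2-methylglycidol) sets the C6 oxygen face; the unactivated vinyl group does not react.

**Step 8**
Reactants: 10 {(2R)-2-[(2R)-2-ethylbut-3-en-1-yl]oxiran-2-yl}methanol
Product: 11 (2R,4R)-2,4-diethylhex-5-ene-1,2-diol
Conditions: Me2CuLi (3 equiv, from MeLi and CuI), Et2O, −40 → 0 °C
Reagents that add atoms: lithium dimethylcuprate, [Li+].C[Cu-]C (made from methyllithium, [Li]C)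
Why: SN2 cuprate opening at the unsubstituted epoxide CH2 turns that carbon into the C6 ethyl group and leaves the tertiary C6–O bond and its configuration intact.

**Step 9**
Reactants: 11 (2R,4R)-2,4-diethylhex-5-ene-1,2-diol
Product: 13 (2R)-2-ethyl-2-[(2R)-2-ethylbut-3-en-1-yl]oxirane, via primary tosylate 12 (not isolated)
Conditions: TsCl (1.1 equiv), Et3N, DMAP (cat.), CH2Cl2, 0 °C; then K2CO3, MeOH, rt
Reagents that add atoms: none
Why: Selective sulfonylation of the primary hydroxyl followed by intramolecular Williamson closure (3-exo-tet) forms the terminal epoxide without breaking the C6–O bond, so C6 stays R.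

**Step 10**
Reactants: 13 (2R)-2-ethyl-2-[(2R)-2-ethylbut-3-en-1-yl]oxirane; 14 methyl prop-2-enoate
Product: 15 methyl (2E,4R)-4-ethyl-5-[(2R)-2-ethyloxiran-2-yl]pent-2-enoate
Conditions: 14 (5 equiv), second-generation Grubbs catalyst RuCl2(=CHPh)(PCy3)(H2IMes) (5 mol%), CH2Cl2, 40 °C
Reagents that add atoms: none
Why: Olefin cross-metathesis of the terminal alkene with the acrylate is E-selective and tolerates the epoxide, and it avoids a free 4,5-epoxy alcohol that would cyclise to a tetrahydrofuran.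

**Step 11**
Reactants: 15 methyl (2E,4R)-4-ethyl-5-[(2R)-2-ethyloxiran-2-yl]pent-2-enoate
Product: 16 methyl (2E,4R,6S)-4,6-diethyl-6-hydroperoxy-7-hydroxyhept-2-enoate
Conditions: H2O2 (anhydrous, about 2 M in Et2O, 10 equiv), H3PMo12O40 (5 mol%), Et2O, rt; used at once
Reagents that add atoms: hydrogen peroxide, OO
Why: Acid-catalysed perhydrolysis of the epoxide opens the more substituted carbon in a borderline SN2 manner with inversion, converting the R epoxide carbon into the S tertiary hydroperoxide at C6 and releasing the C7 hydroxyl.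

**Step 12**
Reactants: 16 methyl (2E,4R,6S)-4,6-diethyl-6-hydroperoxy-7-hydroxyhept-2-enoate
Product: 17 methyl 2-[(3S,4R,6S)-4,6-diethyl-6-(hydroxymethyl)-1,2-dioxan-3-yl]acetate
Conditions: Et2NH (0.5 equiv), CF3CH2OH, rt; chromatography
Reagents that add atoms: none
Why: Intramolecular oxa-Michael addition (6-exo-trig) of the hydroperoxide, which outcompetes the alcohol, proceeds through a chair with the C4 ethyl and the acetate arm equatorial to give the 3,4-trans ring (C3 = S); the reversible conditions favour the same isomer and minor isomers are removed here.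

**Step 13**
Reactants: 17 methyl 2-[(3S,4R,6S)-4,6-diethyl-6-(hydroxymethyl)-1,2-dioxan-3-yl]acetate
Product: 18 methyl 2-[(3S,4R,6S)-4,6-diethyl-6-formyl-1,2-dioxan-3-yl]acetate
Conditions: Dess–Martin periodinane, NaHCO3, CH2Cl2, 0 °C → rt
Reagents that add atoms: none
Why: Dess–Martin oxidation of the neopentyl-type alcohol gives a non-enolisable aldehyde under neutral conditions that the dialkyl peroxide and the ester tolerate.

**Step 14**
Reactants: 19 butanal
Product: 20 trimethyl[(but-1-en-1-yl)oxy]silane (E/Z mixture, geometry irrelevant)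
Conditions: Me3SiCl, Et3N, DMF, 80 °C; distillation
Reagents that add atoms: chlorotrimethylsilane, C[Si](C)(C)Cl
Why: Silyl enol ether formation under House conditions gives a defined butanal enolate equivalent and so prevents self-condensation of butanal in the next step.

**Step 15**
Reactants: 18 methyl 2-[(3S,4R,6S)-4,6-diethyl-6-formyl-1,2-dioxan-3-yl]acetate; 20 trimethyl[(but-1-en-1-yl)oxy]silane
Product: 21 methyl 2-[(3S,4R,6S)-4,6-diethyl-6-(2-ethyl-1-hydroxy-3-oxopropyl)-1,2-dioxan-3-yl]acetate (mixture of diastereomers at the two new centres)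
Conditions: BF3·OEt2 (1.1 equiv), CH2Cl2, −78 °C; aqueous NaHCO3 quench; used crude
Reagents that add atoms: none
Why: Crossed Mukaiyama aldol addition in which the non-enolisable aldehyde can only be the acceptor forms the C7–C8 bond; the two new stereocentres are removed in the next step, so their configuration is irrelevant.

**Step 16**
Reactants: 21 methyl 2-[(3S,4R,6S)-4,6-diethyl-6-(2-ethyl-1-hydroxy-3-oxopropyl)-1,2-dioxan-3-yl]acetate
Product: 23 methyl 2-[(3S,4R,6S)-4,6-diethyl-6-[(1E)-2-formylbut-1-en-1-yl]-1,2-dioxan-3-yl]acetate, via secondary mesylate 22 (not isolated)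
Conditions: MsCl, Et3N, CH2Cl2, 0 °C → rt
Reagents that add atoms: none
Why: Mesylation and E1cB elimination complete the aldol condensation and give the conjugated enal as the E isomer (formyl trans to the ring, ethyl cis), which is the thermodynamically preferred geometry.

**Step 17**
Reactants: 23 methyl 2-[(3S,4R,6S)-4,6-diethyl-6-[(1E)-2-formylbut-1-en-1-yl]-1,2-dioxan-3-yl]acetate
Product: 24 methyl 2-[(3S,4R,6S)-4,6-diethyl-6-[(1E)-2-(hydroxymethyl)but-1-en-1-yl]-1,2-dioxan-3-yl]acetate
Conditions: NaBH4, CeCl3·7H2O, MeOH, −20 °C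
Reagents that add atoms: none
Why: Luche 1,2-reduction of the enal is selective for the aldehyde and leaves the methyl ester and the dialkyl peroxide untouched.

**Step 18**
Reactants: 24 methyl 2-[(3S,4R,6S)-4,6-diethyl-6-[(1E)-2-(hydroxymethyl)but-1-en-1-yl]-1,2-dioxan-3-yl]acetate
Product: 26 methyl 2-[(3S,4R,6S)-6-[(1E)-2-(bromomethyl)but-1-en-1-yl]-4,6-diethyl-1,2-dioxan-3-yl]acetate, via allylic mesylate 25 (not isolated)
Conditions: MsCl, Et3N, THF, 0 °C; then LiBr, 0 °C → rt
Reagents that add atoms: lithium bromide, [Li+].[Br-]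
Why: Mesylation and SN2 displacement by bromide give the primary allylic bromide with the alkene geometry retained and without phosphines that could reduce the peroxide.

**Step 19**
Reactants: 3 (4S)-4-benzyl-3-butanoyl-1,3-oxazolidin-2-one; 26 methyl 2-[(3S,4R,6S)-6-[(1E)-2-(bromomethyl)but-1-en-1-yl]-4,6-diethyl-1,2-dioxan-3-yl]acetate
Product: 27 methyl 2-[(3S,4R,6S)-6-[(1E,4R)-4-{[(4S)-4-benzyl-2-oxo-1,3-oxazolidin-3-yl]carbonyl}-2-ethylhex-1-en-1-yl]-4,6-diethyl-1,2-dioxan-3-yl]acetate
Conditions: 3 (1.5 equiv), NaN(SiMe3)2 (1.45 equiv), THF, −78 °C; then 26, −78 → −40 °C; cold NH4Cl quench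
Reagents that add atoms: none
Why: Evans asymmetric alkylation of the preformed Z-sodium enolate by the reactive allylic bromide, anti to the benzyl group, sets C10 as R; at −78 to −40 °C the imide enolate is too weak a base to enolise the ester or attack the peroxide.

**Step 20**
Reactants: 27 methyl 2-[(3S,4R,6S)-6-[(1E,4R)-4-{[(4S)-4-benzyl-2-oxo-1,3-oxazolidin-3-yl]carbonyl}-2-ethylhex-1-en-1-yl]-4,6-diethyl-1,2-dioxan-3-yl]acetate
Product: 28 methyl 2-[(3S,4R,6S)-4,6-diethyl-6-[(1E,4R)-2-ethyl-4-(hydroxymethyl)hex-1-en-1-yl]-1,2-dioxan-3-yl]acetate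
Conditions: NaBH4 (4 equiv), THF/H2O (4:1), 0 °C → rt, monitored
Reagents that add atoms: none
Why: Reductive removal of the auxiliary with NaBH4 in wet THF exploits the higher electrophilicity of the imide carbonyl over the methyl ester, and borohydride does not cleave the dialkyl peroxide.

**Step 21**
Reactants: 28 methyl 2-[(3S,4R,6S)-4,6-diethyl-6-[(1E,4R)-2-ethyl-4-(hydroxymethyl)hex-1-en-1-yl]-1,2-dioxan-3-yl]acetate
Product: 29 methyl 2-[(3S,4R,6S)-4,6-diethyl-6-[(1E,4R)-2-ethyl-4-formylhex-1-en-1-yl]-1,2-dioxan-3-yl]acetate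
Conditions: Dess–Martin periodinane, NaHCO3, CH2Cl2, 0 °C → rt; used crude
Reagents that add atoms: none
Why: Buffered Dess–Martin oxidation gives the α-branched aldehyde without epimerisation of C10.

**Step 22**
Reactants: 30 1-phenyl-1H-tetrazole-5-thiol; 31 1-bromopropane
Product: 32 1-phenyl-5-(propylsulfanyl)-1H-tetrazole
Conditions: K2CO3, acetone, reflux
Reagents that add atoms: none
Why: SN2 S-alkylation of the thiolate with a primary bromide is clean and high-yielding.

**Step 23**
Reactants: 32 1-phenyl-5-(propylsulfanyl)-1H-tetrazole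
Product: 33 1-phenyl-5-(propylsulfonyl)-1H-tetrazole
Conditions: H2O2 (30% aq, 5 equiv), (NH4)6Mo7O24·4H2O (10 mol%), EtOH, rt
Reagents that add atoms: hydrogen peroxide, OO
Why: Molybdate-catalysed oxidation takes the sulfide through the sulfoxide to the sulfone, the standard preparation of Julia–Kocienski reagents.

**Step 24**
Reactants: 29 methyl 2-[(3S,4R,6S)-4,6-diethyl-6-[(1E,4R)-2-ethyl-4-formylhex-1-en-1-yl]-1,2-dioxan-3-yl]acetate; 33 1-phenyl-5-(propylsulfonyl)-1H-tetrazole
Product: 34 methyl 2-[(3S,4R,6S)-6-[(1E,4R,5E)-2,4-diethylocta-1,5-dien-1-yl]-4,6-diethyl-1,2-dioxan-3-yl]acetate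
Conditions: 33, KN(SiMe3)2, DME, −60 °C, 20 min; then 29, −60 °C → rt
Reagents that add atoms: none
Why: Julia–Kocienski olefination with a premetalated phenyltetrazolyl sulfone in DME gives the disubstituted alkene with high E selectivity, and the cold pre-formed anion adds to the aldehyde faster than it can epimerise C10 or enolise the ester.

**Step 25**
Reactants: 34 methyl 2-[(3S,4R,6S)-6-[(1E,4R,5E)-2,4-diethylocta-1,5-dien-1-yl]-4,6-diethyl-1,2-dioxan-3-yl]acetate
Product: 35 2-[(3S,4R,6S)-6-[(1E,4R,5E)-2,4-diethylocta-1,5-dien-1-yl]-4,6-diethyl-1,2-dioxan-3-yl]acetic acid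
Conditions: LiOH·H2O, THF/H2O (3:1), 0 °C → rt; then 1 M HCl to pH 4 at 0 °C
Reagents that add atoms: lithium hydroxide, [Li+].[OH-]
Why: Saponification of the methyl ester with LiOH is the standard final step for 1,2-dioxane-3-acetates of this family and leaves the peroxide and all stereocentres untouched.

**Compound list**
1 | (4S)-4-benzyl-1,3-oxazolidin-2-one | O=C1OC[C@H](Cc2ccccc2)N1 | starting material
2 | butanoyl chloride | CCCC(Cl)=O | starting material
3 | (4S)-4-benzyl-3-butanoyl-1,3-oxazolidin-2-one | CCCC(=O)N1[C@@H](Cc2ccccc2)COC1=O | intermediate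
4 | tert-butyl 2-(bromomethyl)prop-2-enoate | C=C(CBr)C(=O)OC(C)(C)C | starting material
5 | tert-butyl (4R)-4-{[(4S)-4-benzyl-2-oxo-1,3-oxazolidin-3-yl]carbonyl}-2-methylidenehexanoate | CC[C@H](CC(=C)C(=O)OC(C)(C)C)C(=O)N1[C@@H](Cc2ccccc2)COC1=O | intermediate
6 | tert-butyl (4R)-4-(hydroxymethyl)-2-methylidenehexanoate | CC[C@H](CC(=C)C(=O)OC(C)(C)C)CO | intermediate
7 | tert-butyl (4R)-4-formyl-2-methylidenehexanoate | CC[C@H](CC(=C)C(=O)OC(C)(C)C)C=O | intermediate
8 | tert-butyl (4R)-4-ethyl-2-methylidenehex-5-enoate | CC[C@H](CC(=C)C(=O)OC(C)(C)C)C=C | intermediate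
9 | (4R)-4-ethyl-2-methylidenehex-5-en-1-ol | CC[C@H](CC(=C)CO)C=C | intermediate
10 | {(2R)-2-[(2R)-2-ethylbut-3-en-1-yl]oxiran-2-yl}methanol | CC[C@H](C[C@@]1(CO)CO1)C=C | intermediate
11 | (2R,4R)-2,4-diethylhex-5-ene-1,2-diol | CC[C@H](C[C@](O)(CC)CO)C=C | intermediate
12 | (2R,4R)-2,4-diethyl-2-hydroxyhex-5-en-1-yl 4-methylbenzenesulfonate (primary tosylate) | CC[C@H](C[C@](O)(CC)COS(=O)(=O)c1ccc(C)cc1)C=C | intermediate
13 | (2R)-2-ethyl-2-[(2R)-2-ethylbut-3-en-1-yl]oxirane | CC[C@H](C[C@]1(CC)CO1)C=C | intermediate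
14 | methyl prop-2-enoate | C=CC(=O)OC | starting material
15 | methyl (2E,4R)-4-ethyl-5-[(2R)-2-ethyloxiran-2-yl]pent-2-enoate | CC[C@H](C[C@]1(CC)CO1)/C=C/C(=O)OC | intermediate
16 | methyl (2E,4R,6S)-4,6-diethyl-6-hydroperoxy-7-hydroxyhept-2-enoate | CC[C@H](C[C@@](CC)(CO)OO)/C=C/C(=O)OC | intermediate
17 | methyl 2-[(3S,4R,6S)-4,6-diethyl-6-(hydroxymethyl)-1,2-dioxan-3-yl]acetate | OC[C@]1(CC)C[C@@H](CC)[C@H](CC(=O)OC)OO1 | intermediate
18 | methyl 2-[(3S,4R,6S)-4,6-diethyl-6-formyl-1,2-dioxan-3-yl]acetate | O=C[C@]1(CC)C[C@@H](CC)[C@H](CC(=O)OC)OO1 | intermediate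
19 | butanal | CCCC=O | starting material
20 | trimethyl[(but-1-en-1-yl)oxy]silane (E/Z mixture) | CCC=CO[Si](C)(C)C | intermediate
21 | methyl 2-[(3S,4R,6S)-4,6-diethyl-6-(2-ethyl-1-hydroxy-3-oxopropyl)-1,2-dioxan-3-yl]acetate (diastereomer mixture at the two side-chain centres) | CCC(C=O)C(O)[C@]1(CC)C[C@@H](CC)[C@H](CC(=O)OC)OO1 | intermediate
22 | methyl 2-[(3S,4R,6S)-4,6-diethyl-6-{2-ethyl-1-[(methylsulfonyl)oxy]-3-oxopropyl}-1,2-dioxan-3-yl]acetate (secondary mesylate) | CCC(C=O)C(OS(C)(=O)=O)[C@]1(CC)C[C@@H](CC)[C@H](CC(=O)OC)OO1 | intermediate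
23 | methyl 2-[(3S,4R,6S)-4,6-diethyl-6-[(1E)-2-formylbut-1-en-1-yl]-1,2-dioxan-3-yl]acetate | O=C/C(=C/[C@]1(CC)C[C@@H](CC)[C@H](CC(=O)OC)OO1)CC | intermediate
24 | methyl 2-[(3S,4R,6S)-4,6-diethyl-6-[(1E)-2-(hydroxymethyl)but-1-en-1-yl]-1,2-dioxan-3-yl]acetate | OC/C(=C/[C@]1(CC)C[C@@H](CC)[C@H](CC(=O)OC)OO1)CC | intermediate
25 | methyl 2-[(3S,4R,6S)-4,6-diethyl-6-[(1E)-2-{[(methylsulfonyl)oxy]methyl}but-1-en-1-yl]-1,2-dioxan-3-yl]acetate (allylic mesylate) | CS(=O)(=O)OC/C(=C/[C@]1(CC)C[C@@H](CC)[C@H](CC(=O)OC)OO1)CC | intermediate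
26 | methyl 2-[(3S,4R,6S)-6-[(1E)-2-(bromomethyl)but-1-en-1-yl]-4,6-diethyl-1,2-dioxan-3-yl]acetate | BrC/C(=C/[C@]1(CC)C[C@@H](CC)[C@H](CC(=O)OC)OO1)CC | intermediate
27 | methyl 2-[(3S,4R,6S)-6-[(1E,4R)-4-{[(4S)-4-benzyl-2-oxo-1,3-oxazolidin-3-yl]carbonyl}-2-ethylhex-1-en-1-yl]-4,6-diethyl-1,2-dioxan-3-yl]acetate | CC[C@H](C/C(=C/[C@]1(CC)C[C@@H](CC)[C@H](CC(=O)OC)OO1)CC)C(=O)N1[C@@H](Cc2ccccc2)COC1=O | intermediate
28 | methyl 2-[(3S,4R,6S)-4,6-diethyl-6-[(1E,4R)-2-ethyl-4-(hydroxymethyl)hex-1-en-1-yl]-1,2-dioxan-3-yl]acetate | CC[C@H](C/C(=C/[C@]1(CC)C[C@@H](CC)[C@H](CC(=O)OC)OO1)CC)CO | intermediate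
29 | methyl 2-[(3S,4R,6S)-4,6-diethyl-6-[(1E,4R)-2-ethyl-4-formylhex-1-en-1-yl]-1,2-dioxan-3-yl]acetate | CC[C@H](C/C(=C/[C@]1(CC)C[C@@H](CC)[C@H](CC(=O)OC)OO1)CC)C=O | intermediate
30 | 1-phenyl-1H-tetrazole-5-thiol | Sc1nnnn1-c1ccccc1 | starting material
31 | 1-bromopropane | CCCBr | starting material
32 | 1-phenyl-5-(propylsulfanyl)-1H-tetrazole | CCCSc1nnnn1-c1ccccc1 | intermediate
33 | 1-phenyl-5-(propylsulfonyl)-1H-tetrazole | CCCS(=O)(=O)c1nnnn1-c1ccccc1 | intermediate
34 | methyl 2-[(3S,4R,6S)-6-[(1E,4R,5E)-2,4-diethylocta-1,5-dien-1-yl]-4,6-diethyl-1,2-dioxan-3-yl]acetate | CC/C=C/[C@H](CC)C/C(=C/[C@]1(CC)C[C@@H](CC)[C@H](CC(=O)OC)OO1)CC | intermediate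
35 | 2-[(3S,4R,6S)-6-[(1E,4R,5E)-2,4-diethylocta-1,5-dien-1-yl]-4,6-diethyl-1,2-dioxan-3-yl]acetic acid | CC/C=C/[C@H](CC)C/C(=C/[C@]1(CC)C[C@@H](CC)[C@H](CC(=O)O)OO1)CC | target

**Step count**
Total: 25 steps. Longest linear sequence: 22 steps (steps 1–13, 15–21, 24, 25). Steps 14 and 22–23 are side branches.

**Three steps most likely to fail, with fallbacks**

Step 11 (perhydrolysis of 15). The opening must occur at the tertiary carbon with clean inversion, and the β-hydroxy hydroperoxide is fragile. If yield or stereochemical fidelity is poor, the peroxide is installed instead by cobalt-mediated hydroperoxysilylation, accepting both C6 epimers and separating them after ring closure. The fallback sets out from 13. Isomerisation of the epoxide with Et2Al(TMP) (diethylaluminium 2,2,6,6-tetramethylpiperidide) gives (2E)-2-[(2R)-2-ethylbut-3-en-1-yl]but-2-en-1-ol F1; its geometry and any regioisomeric alkene are irrelevant because all of them give the same tertiary C6 radical later. Cross-metathesis of the vinyl group with 14 gives methyl (2E,4R,6E)-4-ethyl-6-(hydroxymethyl)octa-2,6-dienoate F2. Treatment with Co(thd)2 (bis(2,2,6,6-tetramethylheptane-3,5-dionato)cobalt), O2 and Et3SiH adds hydrogen and the silylperoxy group across the electron-rich trisubstituted alkene only, giving methyl (2E,4R)-4,6-diethyl-7-hydroxy-6-[(triethylsilyl)peroxy]hept-2-enoate F3 as a C6 epimer pair. Bu4NF removes the silyl group and triggers the oxa-Michael closure, giving 17 together with methyl 2-[(3S,4R,6R)-4,6-diethyl-6-(hydroxymethyl)-1,2-dioxan-3-yl]acetate F4, which is removed by chromatography. The route is rejoined at 17.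

Step 15 (Mukaiyama aldol on the hindered α-peroxy aldehyde 18). The Lewis acid may degrade the peroxide, or the neopentyl aldehyde may react sluggishly. The fallback sets out from 18 and replaces the aldol/dehydration pair by a Wittig olefination with the stabilised ylide 2-(triphenylphosphoranylidene)butanal (toluene, 80 °C). This is neutral, E-selective and gives enal 23 directly, where the route is rejoined; no new intermediate is formed.

Step 20 (chemoselective reductive removal of the auxiliary from 27 beside a methyl ester and a peroxide; the same fallback also bypasses the enolate alkylation of step 19). The fallback sets out from 26 and uses an Enders hydrazone alkylation at the aldehyde oxidation level, so no hydride step is needed. Butanal 19 is condensed with RAMP to give (1E)-N-[(2R)-2-(methoxymethyl)pyrrolidin-1-yl]butan-1-imine F5. Its azaenolate (LiN(i-Pr)2, THF, 0 °C) is alkylated with 26 at −100 °C to give methyl 2-[(3S,4R,6S)-4,6-diethyl-6-[(1E,4R)-2-ethyl-4-[(E)-{[(2R)-2-(methoxymethyl)pyrrolidin-1-yl]imino}methyl]hex-1-en-1-yl]-1,2-dioxan-3-yl]acetate F6; RAMP is chosen because SAMP gives the S series with this substituent ranking. Two-phase hydrolysis with aqueous oxalic acid releases aldehyde 29 without epimerisation, where the route is rejoined.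

**Further compounds**
F1 | step 11 | (2E)-2-[(2R)-2-ethylbut-3-en-1-yl]but-2-en-1-ol | CC[C@H](C/C(CO)=C\C)C=C
F2 | step 11 | methyl (2E,4R,6E)-4-ethyl-6-(hydroxymethyl)octa-2,6-dienoate | CC[C@H](C/C(CO)=C\C)/C=C/C(=O)OC
F3 | step 11 | methyl (2E,4R)-4,6-diethyl-7-hydroxy-6-[(triethylsilyl)peroxy]hept-2-enoate (both C6 epimers) | CC[C@H](CC(CC)(CO)OO[Si](CC)(CC)CC)/C=C/C(=O)OC
F4 | step 11 | methyl 2-[(3S,4R,6R)-4,6-diethyl-6-(hydroxymethyl)-1,2-dioxan-3-yl]acetate | OC[C@@]1(CC)C[C@@H](CC)[C@H](CC(=O)OC)OO1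
F0 | step 15 | none | none
F5 | step 20 | (1E)-N-[(2R)-2-(methoxymethyl)pyrrolidin-1-yl]butan-1-imine | CCC/C=N/N1CCC[C@@H]1COC
F6 | step 20 | methyl 2-[(3S,4R,6S)-4,6-diethyl-6-[(1E,4R)-2-ethyl-4-[(E)-{[(2R)-2-(methoxymethyl)pyrrolidin-1-yl]imino}methyl]hex-1-en-1-yl]-1,2-dioxan-3-yl]acetate | CC[C@H](C/C(=C/[C@]1(CC)C[C@@H](CC)[C@H](CC(=O)OC)OO1)CC)/C=N/N1CCC[C@@H]1COC
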